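The readings stem from a simulated flask for substances that don't exist; the scatter is artificial.

The constants of this chemistry are hidden, so the reckoning starts from what the runs give.

| flask | starting material | coupling partner | remark | time |
|---|---|---|---|---|
| red | 11 mM | 11 mM | run made earlier |  |
| grey | 11 mM | 24 mM | run made earlier |  |
| teal | 11 mM | 38 mM | run made earlier |  |
| green | 17 mM | 11.5 mM | run made earlier |  |
| Wednesday's | 30 mM | 50.0 mM |  | 25 h |
| Sunday's | 30 mM | 11.5 mM |  | 25 h |
| Saturday's | 11 mM | 11.5 mM |  | 25 h |
| Monday's | 11 mM | 50.0 mM |  | 25 h |

| run | time / h | target / % | starting material / % |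
|---|---|---|---|
| red | 1.00 | 0 | 99.3 |
| red | 3.00 | 2.1 | 101.2 |
| red | 6.00 | 0 | 98.3 |
| red | 8.00 | 1.5 | 97.7 |
| red | 12.0 | 1.8 | 97.1 |
| grey | 1.00 | 0.4 | 102.7 |
| grey | 3.00 | 0.2 | 97.8 |
| grey | 6.00 | 4.1 | 94.6 |
| grey | 8.00 | 9.0 | 93.9 |
| grey | 12.0 | 16.5 | 84.2 |
| teal | 2.50 | 2.0 | 96.7 |
| teal | 5.00 | 8.1 | 92.0 |
| teal | 8.00 | 18.8 | 80.0 |
| teal | 10.0 | 29.6 | 69.5 |
| teal | 12.0 | 43.8 | 55.7 |
| green | 1.00 | 0.1 | 99.5 |
| green | 3.00 | 0.6 | 100.7 |
| green | 6.00 | 0.8 | 97.4 |
| green | 8.00 | 0.9 | 96.7 |
| green | 12.0 | 6.4 | 94.9 |

(standard deviation of a reading: 1 percentage point)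

- all flasks from highest to lowest amount of target, in percent of the starting material charged, at 25 h (Wednesday's / Sunday's / Saturday's / Monday's)
- the same order at 8.0 d (Wednesday's / Sunday's / Saturday's / Monday's)
- the amount of target, in percent of the starting material charged of the flask you put first, at 25 h
- the amount of target, in percent of the starting material charged of the flask you put last, at 25 h

- a reading or a percentage of target counts all its forms, free or not

How strongly does coupling partner push? At 12.0 h, teal holds 43.8% of target and grey 16.5% from the same starting material. That is a ratio of 2.65 for a partner ratio of 1.58, which reads as an order of 2.12 in coupling partner. Scaled to Monday's charge, teal's reading gives 78.5% at that time.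

How far can each flask go? Call spare partner the charge of coupling partner minus the charge of starting material: zero at equal charges, 39.0 mM in Monday's, 20.0 mM in Wednesday's, 0.500 mM in Saturday's. In Sunday's it is negative, so coupling partner is the limiting reagent there, and one for one its charge allows 38.3%.

Which flask leads? Wednesday's holds more starting material than Monday's, but counted one for one, its spare partner is 40.0% of its partner charge, against 78.0% in Monday's. At the order read above, these one-for-one shares scale the late rate by 0.143 against 0.590, so this reckoning puts Monday's first.

Green reads 6.4% against red's 1.8%, so this reckoning sets Sunday's above Saturday's at 25 h. Saturday's, from red's reading growing with squared time, reaches about 7.81%. By 8.0 d, Sunday's ceiling lies below Saturday's full charge, and this reckoning puts Sunday's last.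

The forecast differs at the head: Wednesday's > Monday's > Sunday's > Saturday's at 25 h and Wednesday's > Monday's > Saturday's > Sunday's at 8.0 d, with 99% (92% to 100%) for the first flask and 9% (4% to 15%) for the last. In its words, “Wednesday's is the faster and should lead”.

The simulation gives Monday's > Wednesday's > Sunday's > Saturday's at 25 h and Monday's > Wednesday's > Saturday's > Sunday's at 8.0 d, with 98.8% for the first flask and 14.2% for the last.

    starting material + coupling partner + by-product → target + 2 by-product (k = 14.0 M⁻² min⁻¹)
    starting material + coupling partner → target + by-product (k = 0.00250 M⁻¹ min⁻¹)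
    coupling partner + target ⇌ idle adduct, settled at all times (K = 1300 M⁻¹)
    starting material + target → side product (k = 0.0210 M⁻¹ min⁻¹)

In the idle adduct, a target holds a second coupling partner, and that draws on the spare partner. At 25.0 h, Monday's 39.0 mM stands against 10.6 mM of idle adduct, and 57.1% of its partner charge stays free. Wednesday's 20.0 mM meets 20.2 mM of idle adduct, with 4.46% of its partner and 6.64% of its starting material left. The neighbour, Saturday's with 29 mM of coupling partner, has a spare partner of 18.0 mM against Saturday's 0.500 mM. It carries 7.74 mM of idle adduct, keeps 45.0% of its partner free and holds 74.5% of target at 25.0 h.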